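**Retrosynthetic overview**
1. Target 17 ⇐ diacetate 16 ⇐ acid 14 + 2,4-dihydroxybenzaldehyde 15. The pyranone of ring C (the 3''-oxy-7''-hydroxycoumarin) is closed last by Perkin–Oglialoro condensation; its C2''/C3'' and the C7–O–C3'' ether oxygen are carried on ring A from the start as an ethyl oxyacetate, so no phenol has to be differentiated after the key step.
2. 14 ⇐ ester 13 ⇐ silyl triflate 6 (source of coumarin-7,8-yne) + caesium sulfonate 9. One step makes both C7'–O and C8'–C6. The plan rests on ring B carrying, on the adjacent carbons C7' and C8' beside the lactone oxygen O1', a hydroxyl group and the bond to C6 of ring A, which is the pattern a C7'–C8' aryne takes up.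
3. 6 ⇐ umbelliferone 1 (C8 iodination, O-silylation, retro-Brook shift, triflation). 9 ⇐ umbelliferone 1 (O-alkylation, C6 chlorosulfonation, buffered hydrolysis).
4. Ring order: the pyranones of rings A and B come ready-made in umbelliferone; the only ring formed is the ring C pyranone in step 9.

Key step: step 7

Assumption: the target SMILES defines no stereocentre and no axial configuration, so the C6–C8' biaryl axis is treated as stereochemically undefined and no stereocontrol is planned.

**Route**

Step 1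
Reactants: 1 umbelliferone (7-hydroxy-2H-chromen-2-one)
Product: 2 7-hydroxy-8-iodo-2H-chromen-2-one
Conditions: I2 (1.0 equiv), KI, 20% aq. NH3, rt; then dil. H2SO4
Reagents that add atoms: iodine, II
Why: Electrophilic aromatic iodination of the phenoxide, in which C8, flanked by the phenoxide oxygen and the ring oxygen, is the most nucleophilic carbon of umbelliferone and one equivalent of iodine should stop at the mono-iodide.

Step 2
Reactants: 2 7-hydroxy-8-iodo-2H-chromen-2-one
Product: 3 8-iodo-7-[(trimethylsilyl)oxy]-2H-chromen-2-one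
Conditions: (Me3Si)2NH, THF, 65 °C; evaporate, use crude under argon
Reagents that add atoms: hexamethyldisilazane, C[Si](C)(C)N[Si](C)(C)C
Why: O-Silylation of the acidic phenol with hexamethyldisilazane gives the silyl ether with ammonia as the only by-product, so the moisture-sensitive ether needs no purification.

Step 3
Reactants: 3 8-iodo-7-[(trimethylsilyl)oxy]-2H-chromen-2-one
Product: 6 2-oxo-8-(trimethylsilyl)-2H-chromen-7-yl trifluoromethanesulfonate, via 8-lithio-7-[(trimethylsilyl)oxy]-2H-chromen-2-one 4 (not isolated), via lithium 2-oxo-8-(trimethylsilyl)-2H-chromen-7-olate 5 (not isolated)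
Conditions: n-BuLi (1.05 equiv), THF, −100 °C; then Tf2O, −100 °C to rt
Reagents that add atoms: trifluoromethanesulfonic anhydride, O=S(=O)(OS(=O)(=O)C(F)(F)F)C(F)(F)F
Why: Retro-Brook (1,3 O-to-C silyl) rearrangement, in which iodine–lithium exchange on the aryl iodide should outrun attack of butyllithium on the lactone at −100 °C, aryllithium 4 takes the silyl group from the neighbouring oxygen, and phenoxide 5 is triflated in the same flask.

Step 4
Reactants: 1 umbelliferone
Product: 7 ethyl 2-[(2-oxo-2H-chromen-7-yl)oxy]acetate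
Conditions: BrCH2CO2Et, K2CO3, acetone, reflux
Reagents that add atoms: ethyl bromoacetate, CCOC(=O)CBr
Why: Williamson ether synthesis of an acidic phenol with a reactive α-halo ester under mild carbonate conditions that leave the lactone untouched.

Step 5
Reactants: 7 ethyl 2-[(2-oxo-2H-chromen-7-yl)oxy]acetate
Product: 8 ethyl 2-{[6-(chlorosulfonyl)-2-oxo-2H-chromen-7-yl]oxy}acetate
Conditions: ClSO3H (neat, excess), 0 °C to 40 °C; pour on ice, filter
Reagents that add atoms: chlorosulfonic acid, OS(=O)(=O)Cl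
Why: Electrophilic chlorosulfonation directed to C6, which is ortho to the ether oxygen and para to the ring oxygen while C8 is hemmed in between two oxygens; aryloxyacetate ethyl esters are known to survive this reagent.

Step 6
Reactants: 8 ethyl 2-{[6-(chlorosulfonyl)-2-oxo-2H-chromen-7-yl]oxy}acetate
Product: 9 caesium 7-(2-ethoxy-2-oxoethoxy)-2-oxo-2H-chromene-6-sulfonate
Conditions: CsOAc (2.0 equiv), acetone/H2O (1:1), 40 °C; evaporate (PhMe azeotrope); recrystallise from EtOH/H2O; dry at 80 °C in vacuo
Reagents that add atoms: water, O; caesium acetate, CC(=O)[O-].[Cs+]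
Why: Hydrolysis of the sulfonyl chloride in an acetate buffer, whose near-neutral pH spares the ethyl ester and the lactone, with crystallisation to remove CsCl so that no competing nucleophile enters the key step.

Step 7
Reactants: 6 2-oxo-8-(trimethylsilyl)-2H-chromen-7-yl trifluoromethanesulfonate; 9 caesium 7-(2-ethoxy-2-oxoethoxy)-2-oxo-2H-chromene-6-sulfonate
Product: 13 ethyl 2-{[6-(7-hydroxy-2-oxo-2H-chromen-8-yl)-2-oxo-2H-chromen-7-yl]oxy}acetate, via coumarin-7,8-yne 10 (not isolated), via C8'-carbanion of the aryl sulfonate ester 11 (not isolated), via caesium phenoxide of the biaryl 12 (not isolated)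
Conditions: 9 (3 equiv), CsF (3 equiv), 18-crown-6 (3 equiv), DME, 60 °C, 6 added over 6 h; then 1 M HCl
Reagents that add atoms: none
Why: Proposed new method: fluoride strips the silyl group of 6 and loss of triflate gives aryne 10; a sulfonate oxygen of 9 adds to C7', the aryne carbon remote from O1', which places the negative charge of 11 on C8' next to the inductively withdrawing lactone oxygen, and this carbanion attacks the sulfur-bearing C6 of ring A in a five-membered array (C8', C7', O, S, C6) through a spirocyclic σ-complex, after which C–S cleavage and extrusion of SO2 leave phenoxide 12. The nearest established chemistry is the fluoride-triggered reaction of arynes with arenesulfonamides, where N-arylation is followed by Truce–Smiles aryl migration and SO2 loss to 2-aminobiaryls, and the insertion of arynes into the C–O bond of carboxylic acids shows that weakly basic oxygen anions can add; a sulfonate oxygen has not been used in this way. No ring is closed, the spiro ring being transient, and no stereocentre is formed. The step needs oxygen attack at C7' and not C8', which O1' secures as an alkoxy group does in 3-alkoxyarynes, and aryl transfer from C6, which the sulfonyl group fixes. Ring A carries no nitro-type activation, so ipso attack relies on the electron-poor coumarin nucleus, the sulfonyl ester at the ipso carbon and intramolecularity; attack at sulfur through a four-membered array (anionic thia-Fries) and protonation of 11 are the competitors. A non-protic ether solvent, excess sulfonate and slow addition of 6 are chosen to hold back protonation and O-arylation of 12 by further aryne.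

Step 8
Reactants: 13 ethyl 2-{[6-(7-hydroxy-2-oxo-2H-chromen-8-yl)-2-oxo-2H-chromen-7-yl]oxy}acetate
Product: 14 2-{[6-(7-hydroxy-2-oxo-2H-chromen-8-yl)-2-oxo-2H-chromen-7-yl]oxy}acetic acid
Conditions: 2 M HCl, 1,4-dioxane/H2O, 80 °C
Reagents that add atoms: water, O
Why: Acid-catalysed ester hydrolysis, chosen over saponification because both coumarin lactones and the biaryl phenol are inert to aqueous acid.

Step 9
Reactants: 14 2-{[6-(7-hydroxy-2-oxo-2H-chromen-8-yl)-2-oxo-2H-chromen-7-yl]oxy}acetic acid; 15 2,4-dihydroxybenzaldehyde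
Product: 16 3-{[6-(7-acetoxy-2-oxo-2H-chromen-8-yl)-2-oxo-2H-chromen-7-yl]oxy}-2-oxo-2H-chromen-7-yl acetate
Conditions: Ac2O, Et3N, 110 °C
Reagents that add atoms: acetic anhydride, CC(=O)OC(C)=O
Why: Perkin–Oglialoro condensation, in which acetic anhydride and triethylamine turn the aryloxyacetic acid into an enolisable mixed anhydride whose α-carbon condenses with the aldehyde while the carboxyl carbon acylates the 2-hydroxyl, closing the ring C pyranone with the C3''–O bond already in place; both free phenols end as acetates.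

Step 10
Reactants: 16 3-{[6-(7-acetoxy-2-oxo-2H-chromen-8-yl)-2-oxo-2H-chromen-7-yl]oxy}-2-oxo-2H-chromen-7-yl acetate
Product: 17 7-hydroxy-8-{7-[(7-hydroxy-2-oxo-2H-chromen-3-yl)oxy]-2-oxo-2H-chromen-6-yl}-2H-chromen-2-one
Conditions: 3 M HCl, 1,4-dioxane/H2O, 70 °C
Reagents that add atoms: none
Why: Acid-catalysed hydrolysis of the two aryl acetates, under which the three lactones and the electron-poor 3-aryloxy enol ether should stay intact.

**Compound list**
1 | umbelliferone (7-hydroxy-2H-chromen-2-one) | O=c1ccc2ccc(O)cc2o1 | starting material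
2 | 7-hydroxy-8-iodo-2H-chromen-2-one | O=c1ccc2ccc(O)c(I)c2o1 | intermediate
3 | 8-iodo-7-[(trimethylsilyl)oxy]-2H-chromen-2-one | O=c1ccc2ccc(O[Si](C)(C)C)c(I)c2o1 | intermediate
4 | 8-lithio-7-[(trimethylsilyl)oxy]-2H-chromen-2-one | [Li]c1c(O[Si](C)(C)C)ccc2ccc(=O)oc12 | intermediate
5 | lithium 2-oxo-8-(trimethylsilyl)-2H-chromen-7-olate | [Li+].[O-]c1ccc2ccc(=O)oc2c1[Si](C)(C)C | intermediate
6 | 2-oxo-8-(trimethylsilyl)-2H-chromen-7-yl trifluoromethanesulfonate | O=c1ccc2ccc(OS(=O)(=O)C(F)(F)F)c([Si](C)(C)C)c2o1 | intermediate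
7 | ethyl 2-[(2-oxo-2H-chromen-7-yl)oxy]acetate | CCOC(=O)COc1ccc2ccc(=O)oc2c1 | intermediate
8 | ethyl 2-{[6-(chlorosulfonyl)-2-oxo-2H-chromen-7-yl]oxy}acetate | CCOC(=O)COc1cc2oc(=O)ccc2cc1S(=O)(=O)Cl | intermediate
9 | caesium 7-(2-ethoxy-2-oxoethoxy)-2-oxo-2H-chromene-6-sulfonate | [Cs+].CCOC(=O)COc1cc2oc(=O)ccc2cc1S(=O)(=O)[O-] | intermediate
10 | coumarin-7,8-yne (7,8-didehydro-2H-chromen-2-one) | O=C1C=CC2=C(O1)C#CC=C2 | intermediate
11 | caesium 7-({[7-(2-ethoxy-2-oxoethoxy)-2-oxo-2H-chromen-6-yl]sulfonyl}oxy)-2-oxo-2H-chromen-8-ide | [Cs+].CCOC(=O)COc1cc2oc(=O)ccc2cc1S(=O)(=O)Oc1ccc2ccc(=O)oc2[c-]1 | intermediate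
12 | caesium 8-[7-(2-ethoxy-2-oxoethoxy)-2-oxo-2H-chromen-6-yl]-2-oxo-2H-chromen-7-olate | [Cs+].CCOC(=O)COc1cc2oc(=O)ccc2cc1-c1c([O-])ccc2ccc(=O)oc12 | intermediate
13 | ethyl 2-{[6-(7-hydroxy-2-oxo-2H-chromen-8-yl)-2-oxo-2H-chromen-7-yl]oxy}acetate | CCOC(=O)COc1cc2oc(=O)ccc2cc1-c1c(O)ccc2ccc(=O)oc12 | intermediate
14 | 2-{[6-(7-hydroxy-2-oxo-2H-chromen-8-yl)-2-oxo-2H-chromen-7-yl]oxy}acetic acid | OC(=O)COc1cc2oc(=O)ccc2cc1-c1c(O)ccc2ccc(=O)oc12 | intermediate
15 | 2,4-dihydroxybenzaldehyde | O=Cc1ccc(O)cc1O | starting material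
16 | 3-{[6-(7-acetoxy-2-oxo-2H-chromen-8-yl)-2-oxo-2H-chromen-7-yl]oxy}-2-oxo-2H-chromen-7-yl acetate | CC(=O)Oc1ccc2cc(Oc3cc4oc(=O)ccc4cc3-c3c(OC(C)=O)ccc4ccc(=O)oc34)c(=O)oc2c1 | intermediate
17 | 7-hydroxy-8-{7-[(7-hydroxy-2-oxo-2H-chromen-3-yl)oxy]-2-oxo-2H-chromen-6-yl}-2H-chromen-2-one | O=c1ccc2cc(-c3c(O)ccc4ccc(=O)oc34)c(Oc3cc4ccc(O)cc4oc3=O)cc2o1 | target

**Step count**
Total: 10 steps. Longest linear sequence: 7 steps (steps 1, 2, 3, 7, 8, 9, 10, or equally steps 4, 5, 6, 7, 8, 9, 10).

**Steps most likely to fail**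

1. Step 7 (the proposed new method). The sulfonate may add to the aryne too slowly or reversibly. The C8' carbanion may be protonated or attack sulfur before it reaches C6. The product phenoxide may consume further aryne by O-arylation. Fallback with known chemistry, setting out from 2 and 8 and returning at 13: phenol 2 is sulfonylated with sulfonyl chloride 8 (Et3N, cat. DMAP, CH2Cl2, 0 °C) to give 8-iodo-2-oxo-2H-chromen-7-yl 7-(2-ethoxy-2-oxoethoxy)-2-oxo-2H-chromene-6-sulfonate F1. Slow addition of Bu3SnH and AIBN in refluxing benzene then generates the C8' aryl radical. This radical undergoes the established 1,5-ipso substitution at the sulfonyl-bearing C6 (radical Truce–Smiles rearrangement of 2-iodoaryl arenesulfonates), loses SO2 and is reduced to phenol 13. The alkoxy group ortho to sulfur is expected to favour ipso attack over addition at C5.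

2. Step 3. Addition of butyllithium to the lactone carbonyl or to C4 may compete with iodine–lithium exchange, and the O-silyl group may be lost before it migrates. Fallback, setting out from 2 and returning at 6, replaces the organolithium by cross-coupling. Phenol 2 is protected (MOMCl, i-Pr2NEt, CH2Cl2) as 8-iodo-7-(methoxymethoxy)-2H-chromen-2-one F2. Silylation with Me3SiSiMe3 under zerovalent palladium catalysis (Pd2(dba)3, 2-(di-tert-butylphosphino)biphenyl, LiOAc, DMF, 100 °C) gives 7-(methoxymethoxy)-8-(trimethylsilyl)-2H-chromen-2-one F3. Dilute HCl in MeOH at rt frees 7-hydroxy-8-(trimethylsilyl)-2H-chromen-2-one F4, and Tf2O with pyridine in CH2Cl2 at 0 °C gives 6.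

3. Step 9. Self-condensation of the aldehyde with acetic anhydride to a simple coumarin may compete, and enolisation of the hindered mixed anhydride may be sluggish. Fallback, setting out from 14 and 15 and returning at 17, builds ring C stepwise without hot anhydride. Aldehyde 15 is protected selectively at the non-chelated 4-hydroxyl (MOMCl, K2CO3, acetone) as 2-hydroxy-4-(methoxymethoxy)benzaldehyde F5. Acid 14 is acetylated (Ac2O, pyridine, then aqueous work-up) to 2-{[6-(7-acetoxy-2-oxo-2H-chromen-8-yl)-2-oxo-2H-chromen-7-yl]oxy}acetic acid F6. Carbodiimide esterification of F6 with F5 (EDC·HCl, DMAP, CH2Cl2) gives 2-formyl-5-(methoxymethoxy)phenyl 2-{[6-(7-acetoxy-2-oxo-2H-chromen-8-yl)-2-oxo-2H-chromen-7-yl]oxy}acetate F7. DBU in MeCN closes the pyranone by intramolecular Knoevenagel condensation to 8-{7-[(7-(methoxymethoxy)-2-oxo-2H-chromen-3-yl)oxy]-2-oxo-2H-chromen-6-yl}-2-oxo-2H-chromen-7-yl acetate F8. HCl in MeOH at 50 °C removes the methoxymethyl and acetyl groups to give 17.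

**Further compounds**
F1 | step 7 | 8-iodo-2-oxo-2H-chromen-7-yl 7-(2-ethoxy-2-oxoethoxy)-2-oxo-2H-chromene-6-sulfonate | CCOC(=O)COc1cc2oc(=O)ccc2cc1S(=O)(=O)Oc1ccc2ccc(=O)oc2c1I
F2 | step 3 | 8-iodo-7-(methoxymethoxy)-2H-chromen-2-one | COCOc1ccc2ccc(=O)oc2c1I
F3 | step 3 | 7-(methoxymethoxy)-8-(trimethylsilyl)-2H-chromen-2-one | COCOc1ccc2ccc(=O)oc2c1[Si](C)(C)C
F4 | step 3 | 7-hydroxy-8-(trimethylsilyl)-2H-chromen-2-one | Oc1ccc2ccc(=O)oc2c1[Si](C)(C)C
F5 | step 9 | 2-hydroxy-4-(methoxymethoxy)benzaldehyde | COCOc1ccc(C=O)c(O)c1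
F6 | step 9 | 2-{[6-(7-acetoxy-2-oxo-2H-chromen-8-yl)-2-oxo-2H-chromen-7-yl]oxy}acetic acid | CC(=O)Oc1ccc2ccc(=O)oc2c1-c1cc2ccc(=O)oc2cc1OCC(=O)O
F7 | step 9 | 2-formyl-5-(methoxymethoxy)phenyl 2-{[6-(7-acetoxy-2-oxo-2H-chromen-8-yl)-2-oxo-2H-chromen-7-yl]oxy}acetate | CC(=O)Oc1ccc2ccc(=O)oc2c1-c1cc2ccc(=O)oc2cc1OCC(=O)Oc1cc(OCOC)ccc1C=O
F8 | step 9 | 8-{7-[(7-(methoxymethoxy)-2-oxo-2H-chromen-3-yl)oxy]-2-oxo-2H-chromen-6-yl}-2-oxo-2H-chromen-7-yl acetate | COCOc1ccc2cc(Oc3cc4oc(=O)ccc4cc3-c3c(OC(C)=O)ccc4ccc(=O)oc34)c(=O)oc2c1
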